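**Retrosynthetic overview**
- Last operations: fluoride removal of three silyl groups; before that, the aryl–CH2 bond from an arylmagnesium bromide (bis-silylated 2-bromo-6-methylhydroquinone) and a primary allylic bromide by Cu-catalysed SN2 coupling.
- Key C4–C5 bond: catalytic enantioselective vinylogous Mukaiyama aldol between a furan-bearing (2E,6E)-dienal (C15) and the silyl dienol ether of methyl 3-methylbut-2-enoate; it sets the 5S carbinol and the 2E trisubstituted alkene together.
- The dienal comes from geranyl acetate (both E alkenes bought): terminal allylic oxidation, bromide, Cu-catalysed coupling with 2-methylbut-3-yne-1,2-diol.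
- Rings: the benzene ring is bought (4-hydroxy-3-methylbenzaldehyde, then bromination and Dakin oxidation); the furan is the only ring made, by AgNO3-catalysed cyclisation–dehydration of the alkynediol, before the aldol.

Assumption: the (S,S) antipode of the binaphthyldiamine-derived bisphosphoramide sends the dienol ether to the Si face of the enal (the (R,R) antipode being Re-selective); this is from memory, so the configuration of 15 is confirmed by Mosher ester analysis before material is carried on.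

**Route**

Step 1
Reactants: 1 geranyl acetate
Product: 2 (2E,6E)-8-hydroxy-3,7-dimethylocta-2,6-dien-1-yl acetate
Conditions: SeO2 (0.1 equiv), t-BuOOH (70% aq., 3 equiv), salicylic acid (0.1 equiv), CH2Cl2, rt, 30 h
Reagents that add atoms: tert-butyl hydroperoxide, CC(C)(C)OO (oxygen source, relayed by catalytic SeO2, O=[Se]=O)
Why: Sharpless-modified Riley allylic oxidation (ene reaction then [2,3]-sigmatropic shift) hydroxylates the terminal E-methyl group selectively while the alkene next to the acetate is deactivated and both geometries are kept.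

Step 2
Reactants: 2 (2E,6E)-8-hydroxy-3,7-dimethylocta-2,6-dien-1-yl acetate
Product: 3 (2E,6E)-8-bromo-3,7-dimethylocta-2,6-dien-1-yl acetate
Conditions: PPh3, CBr4, CH2Cl2, 0 °C
Reagents that add atoms: carbon tetrabromide, BrC(Br)(Br)Br
Why: Appel bromination converts the primary allylic alcohol into the bromide by SN2 at the CH2 under neutral conditions that leave the acetate and alkene geometry alone.

Step 3
Reactants: 4 hydroxyacetone
Product: 5 2-methylbut-3-yne-1,2-diol (racemic)
Conditions: HC≡CMgBr (2.5 equiv, 0.5 M in THF), 0 °C to rt; water quench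
Reagents that add atoms: ethynylmagnesium bromide, C#C[Mg]Br
Why: Grignard 1,2-addition to the ketone after the first equivalent deprotonates the hydroxyl; the new carbinol centre is racemic and is destroyed later when the furan aromatises.

Step 4
Reactants: 3 (2E,6E)-8-bromo-3,7-dimethylocta-2,6-dien-1-yl acetate; 5 2-methylbut-3-yne-1,2-diol
Product: 6 (2E,6E)-11,12-dihydroxy-3,7,11-trimethyldodeca-2,6-dien-9-yn-1-yl acetate (racemic at C11)
Conditions: CuI (0.2 equiv), K2CO3 (1.5 equiv), Bu4NBr, DMF, rt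
Reagents that add atoms: none
Why: Jeffery-type Cu-catalysed alkynyl–allyl coupling, in which the copper acetylide displaces the unhindered primary allylic bromide (SN2) to give the skipped enyne with the 6E alkene retained and the free diol and acetate tolerated.

Step 5
Reactants: 6 (2E,6E)-11,12-dihydroxy-3,7,11-trimethyldodeca-2,6-dien-9-yn-1-yl acetate
Product: 8 (2E,6E)-3,7-dimethyl-8-(4-methylfuran-2-yl)octa-2,6-dien-1-yl acetate, via dihydrofuranol 7 (not isolated)
Conditions: AgNO3 on silica gel (10 wt %, 0.1 equiv Ag), CH2Cl2, rt, dark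
Reagents that add atoms: none
Why: Ag-catalysed 5-endo-dig hydroalkoxylation of the 3-alkyne-1,2-diol by its primary hydroxyl followed by loss of water from the tertiary carbinol (Knight-type furan synthesis) forms the 2,4-disubstituted furan ring.

Step 6
Reactants: 8 (2E,6E)-3,7-dimethyl-8-(4-methylfuran-2-yl)octa-2,6-dien-1-yl acetate
Product: 9 (2E,6E)-3,7-dimethyl-8-(4-methylfuran-2-yl)octa-2,6-dien-1-ol
Conditions: K2CO3 (0.2 equiv), MeOH, rt
Reagents that add atoms: none
Why: Base-catalysed transesterification (methanolysis) frees the primary allylic alcohol without touching the furan or the alkenes.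

Step 7
Reactants: 9 (2E,6E)-3,7-dimethyl-8-(4-methylfuran-2-yl)octa-2,6-dien-1-ol
Product: 10 (2E,6E)-3,7-dimethyl-8-(4-methylfuran-2-yl)octa-2,6-dienal
Conditions: activated MnO2 (15 equiv), CH2Cl2, rt
Reagents that add atoms: none
Why: MnO2 allylic oxidation is selective for the allylic alcohol, stops at the enal and keeps the 2E geometry as it does for geraniol to geranial.

Step 8
Reactants: 11 methyl 3-methylbut-2-enoate
Product: 13 tert-butyl[(1-methoxy-3-methylbuta-1,3-dien-1-yl)oxy]dimethylsilane (ketene acetal geometry not controlled and not needed), via lithium dienolate 12 (not isolated)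
Conditions: LiN(i-Pr)2, THF/DMPU, −78 °C; TBSCl, −78 °C to rt; distil
Reagents that add atoms: tert-butyldimethylsilyl chloride, CC(C)(C)[Si](C)(C)Cl
Why: Kinetic γ-deprotonation gives the extended dienolate and O-silylation traps it as the silyl dienol ether (silyl ketene acetal formation).

Step 9
Reactants: 10 (2E,6E)-3,7-dimethyl-8-(4-methylfuran-2-yl)octa-2,6-dienal; 13 tert-butyl[(1-methoxy-3-methylbuta-1,3-dien-1-yl)oxy]dimethylsilane
Product: 15 methyl (2E,5S,6E,10E)-5-hydroxy-3,7,11-trimethyl-12-(4-methylfuran-2-yl)dodeca-2,6,10-trienoate, via trichlorosilyl ether 14 (not isolated)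
Conditions: SiCl4 (1.1 equiv), (S,S)-bisphosphoramide (5 mol %; pentane-1,5-diyl-linked bis-phosphoramide built from (S)-N,N′-dimethyl-1,1′-binaphthyl-2,2′-diamine), i-Pr2NEt (0.2 equiv), CH2Cl2, −78 °C; then cold sat. aq. NaHCO3
Reagents that add atoms: none
Why: Denmark-type Lewis-base-activated SiCl4 vinylogous Mukaiyama aldol, in which the chiral cationic silicon complex binds the enal and the dienol ether attacks only through its γ-carbon in an open transition state on the Si face (5S) from its s-trans form (2E), the amine buffer and −78 °C protecting the furan.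

Step 10
Reactants: 15 methyl (2E,5S,6E,10E)-5-hydroxy-3,7,11-trimethyl-12-(4-methylfuran-2-yl)dodeca-2,6,10-trienoate
Product: 16 methyl (2E,5S,6E,10E)-5-[(tert-butyldimethylsilyl)oxy]-3,7,11-trimethyl-12-(4-methylfuran-2-yl)dodeca-2,6,10-trienoate
Conditions: TBSCl, imidazole, DMAP (4-dimethylaminopyridine, cat.), DMF, rt
Reagents that add atoms: tert-butyldimethylsilyl chloride, CC(C)(C)[Si](C)(C)Cl
Why: Silylation of the secondary allylic alcohol under basic conditions masks it for the reduction, bromination and Grignard steps without risk to the stereocentre.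

Step 11
Reactants: 16 methyl (2E,5S,6E,10E)-5-[(tert-butyldimethylsilyl)oxy]-3,7,11-trimethyl-12-(4-methylfuran-2-yl)dodeca-2,6,10-trienoate
Product: 17 (2E,5S,6E,10E)-5-[(tert-butyldimethylsilyl)oxy]-3,7,11-trimethyl-12-(4-methylfuran-2-yl)dodeca-2,6,10-trien-1-ol
Conditions: i-Bu2AlH (2.5 equiv), CH2Cl2, −78 °C; aq. potassium sodium tartrate
Reagents that add atoms: none
Why: i-Bu2AlH 1,2-reduction of the enoate gives the primary allylic alcohol with the 2E alkene and silyl ether intact.

Step 12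
Reactants: 17 (2E,5S,6E,10E)-5-[(tert-butyldimethylsilyl)oxy]-3,7,11-trimethyl-12-(4-methylfuran-2-yl)dodeca-2,6,10-trien-1-ol
Product: 18 (2E,5S,6E,10E)-1-bromo-5-[(tert-butyldimethylsilyl)oxy]-3,7,11-trimethyl-12-(4-methylfuran-2-yl)dodeca-2,6,10-triene
Conditions: PPh3, CBr4, 2,6-lutidine (0.1 equiv), CH2Cl2, −20 to 0 °C; used at once
Reagents that add atoms: carbon tetrabromide, BrC(Br)(Br)Br
Why: Appel bromination gives the primary allylic bromide by SN2 under neutral conditions that spare the furan, the silyl ether and the alkene geometry.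

Step 13
Reactants: 19 4-hydroxy-3-methylbenzaldehyde
Product: 20 3-bromo-4-hydroxy-5-methylbenzaldehyde
Conditions: Br2 (1.05 equiv), NaOAc, AcOH, rt
Reagents that add atoms: bromine, BrBr
Why: Electrophilic aromatic bromination goes to the only free position ortho to the phenol, which is also meta to the formyl group.

Step 14
Reactants: 20 3-bromo-4-hydroxy-5-methylbenzaldehyde
Product: 22 2-bromo-6-methylbenzene-1,4-diol, via aryl formate 21 (not isolated)
Conditions: 30% H2O2, 1 M NaOH, THF/H2O, 0 °C to rt, N2; then 1 M HCl, aq. Na2S2O4 wash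
Reagents that add atoms: hydrogen peroxide, OO
Why: Dakin oxidation (aryl migration in the hydroperoxide adduct, then hydrolysis of the formate) replaces the formyl group para to the phenol by hydroxyl, giving the hydroquinone with bromine and methyl flanking one oxygen.

Step 15
Reactants: 22 2-bromo-6-methylbenzene-1,4-diol
Product: 23 [(2-bromo-6-methyl-1,4-phenylene)bis(oxy)]bis(tert-butyldimethylsilane)
Conditions: TBSCl (2.5 equiv), imidazole (5 equiv), DMF, 40 °C
Reagents that add atoms: tert-butyldimethylsilyl chloride, CC(C)(C)[Si](C)(C)Cl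
Why: Double silylation protects both phenols with groups that survive Grignard formation and leave at the end with fluoride instead of acid.

Step 16
Reactants: 23 [(2-bromo-6-methyl-1,4-phenylene)bis(oxy)]bis(tert-butyldimethylsilane); 18 (2E,5S,6E,10E)-1-bromo-5-[(tert-butyldimethylsilyl)oxy]-3,7,11-trimethyl-12-(4-methylfuran-2-yl)dodeca-2,6,10-triene
Product: 25 tert-butyl{[(2E,5S,6E,10E)-1-[2,5-bis(tert-butyldimethylsilyloxy)-3-methylphenyl]-3,7,11-trimethyl-12-(4-methylfuran-2-yl)dodeca-2,6,10-trien-5-yl]oxy}dimethylsilane, via arylmagnesium bromide 24 (not isolated)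
Conditions: Mg turnings (I2-activated), THF, 50 °C; then Li2CuCl4 (5 mol %), 18 (0.7 equiv), THF, −40 to 0 °C
Reagents that add atoms: none
Why: Kochi-type Cu-catalysed Grignard cross-coupling, in which the aryl Grignard reagent (no silyl migration, unlike the aryllithium) displaces the primary allylic bromide at the α-carbon because the γ,γ-disubstituted terminus disfavours SN2′, so the 2E alkene and the remote stereocentre are kept.

Step 17
Reactants: 25 tert-butyl{[(2E,5S,6E,10E)-1-[2,5-bis(tert-butyldimethylsilyloxy)-3-methylphenyl]-3,7,11-trimethyl-12-(4-methylfuran-2-yl)dodeca-2,6,10-trien-5-yl]oxy}dimethylsilane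
Product: 26 2-[(2E,5S,6E,10E)-5-hydroxy-3,7,11-trimethyl-12-(4-methylfuran-2-yl)dodeca-2,6,10-trien-1-yl]-6-methylbenzene-1,4-diol
Conditions: Bu4NF (4 equiv), AcOH (4 equiv), degassed THF, 0 °C to rt, argon; aq. NH4Cl/Na2S2O4 work-up
Reagents that add atoms: none
Why: Buffered fluoride desilylation removes the two aryl and one allylic silyl ethers at near-neutral pH, which avoids ionising the allylic alcohol, protonating the furan or oxidising the hydroquinone, and leaves the 5S centre untouched.

**Compound list**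
1 | geranyl acetate, (2E)-3,7-dimethylocta-2,6-dien-1-yl acetate | CC(=O)OC/C=C(C)/CCC=C(C)C | starting material
2 | (2E,6E)-8-hydroxy-3,7-dimethylocta-2,6-dien-1-yl acetate | CC(=O)OC/C=C(C)/CC/C=C(C)/CO | intermediate
3 | (2E,6E)-8-bromo-3,7-dimethylocta-2,6-dien-1-yl acetate | CC(=O)OC/C=C(C)/CC/C=C(C)/CBr | intermediate
4 | hydroxyacetone | CC(=O)CO | starting material
5 | 2-methylbut-3-yne-1,2-diol (racemic) | C#CC(C)(O)CO | intermediate
6 | (2E,6E)-11,12-dihydroxy-3,7,11-trimethyldodeca-2,6-dien-9-yn-1-yl acetate (racemic at C11) | CC(=O)OC/C=C(C)/CC/C=C(C)/CC#CC(C)(O)CO | intermediate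
7 | (2E,6E)-8-(4-hydroxy-4-methyl-4,5-dihydrofuran-2-yl)-3,7-dimethylocta-2,6-dien-1-yl acetate (racemic) | CC(=O)OC/C=C(C)/CC/C=C(C)/CC1=CC(C)(O)CO1 | intermediate (not isolated)
8 | (2E,6E)-3,7-dimethyl-8-(4-methylfuran-2-yl)octa-2,6-dien-1-yl acetate | CC(=O)OC/C=C(C)/CC/C=C(C)/Cc1cc(C)co1 | intermediate
9 | (2E,6E)-3,7-dimethyl-8-(4-methylfuran-2-yl)octa-2,6-dien-1-ol | OC/C=C(C)/CC/C=C(C)/Cc1cc(C)co1 | intermediate
10 | (2E,6E)-3,7-dimethyl-8-(4-methylfuran-2-yl)octa-2,6-dienal | O=C/C=C(C)/CC/C=C(C)/Cc1cc(C)co1 | intermediate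
11 | methyl 3-methylbut-2-enoate | COC(=O)C=C(C)C | starting material
12 | lithium 1-methoxy-3-methylbuta-1,3-dien-1-olate | [Li]OC(OC)=CC(C)=C | intermediate (not isolated)
13 | tert-butyl[(1-methoxy-3-methylbuta-1,3-dien-1-yl)oxy]dimethylsilane | COC(O[Si](C)(C)C(C)(C)C)=CC(C)=C | intermediate
14 | methyl (2E,5S,6E,10E)-3,7,11-trimethyl-12-(4-methylfuran-2-yl)-5-[(trichlorosilyl)oxy]dodeca-2,6,10-trienoate | C/C(=C\[C@@H](O[Si](Cl)(Cl)Cl)C/C(C)=C/C(=O)OC)CC/C=C(\C)Cc1cc(C)co1 | intermediate (not isolated)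
15 | methyl (2E,5S,6E,10E)-5-hydroxy-3,7,11-trimethyl-12-(4-methylfuran-2-yl)dodeca-2,6,10-trienoate | C/C(=C\[C@@H](O)C/C(C)=C/C(=O)OC)CC/C=C(\C)Cc1cc(C)co1 | intermediate
16 | methyl (2E,5S,6E,10E)-5-[(tert-butyldimethylsilyl)oxy]-3,7,11-trimethyl-12-(4-methylfuran-2-yl)dodeca-2,6,10-trienoate | C/C(=C\[C@@H](O[Si](C)(C)C(C)(C)C)C/C(C)=C/C(=O)OC)CC/C=C(\C)Cc1cc(C)co1 | intermediate
17 | (2E,5S,6E,10E)-5-[(tert-butyldimethylsilyl)oxy]-3,7,11-trimethyl-12-(4-methylfuran-2-yl)dodeca-2,6,10-trien-1-ol | C/C(=C\[C@@H](O[Si](C)(C)C(C)(C)C)C/C(C)=C/CO)CC/C=C(\C)Cc1cc(C)co1 | intermediate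
18 | (2E,5S,6E,10E)-1-bromo-5-[(tert-butyldimethylsilyl)oxy]-3,7,11-trimethyl-12-(4-methylfuran-2-yl)dodeca-2,6,10-triene | C/C(=C\[C@@H](O[Si](C)(C)C(C)(C)C)C/C(C)=C/CBr)CC/C=C(\C)Cc1cc(C)co1 | intermediate
19 | 4-hydroxy-3-methylbenzaldehyde | Cc1cc(C=O)ccc1O | starting material
20 | 3-bromo-4-hydroxy-5-methylbenzaldehyde | Cc1cc(C=O)cc(Br)c1O | intermediate
21 | 3-bromo-4-hydroxy-5-methylphenyl formate | Cc1cc(OC=O)cc(Br)c1O | intermediate (not isolated)
22 | 2-bromo-6-methylbenzene-1,4-diol | Cc1cc(O)cc(Br)c1O | intermediate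
23 | [(2-bromo-6-methyl-1,4-phenylene)bis(oxy)]bis(tert-butyldimethylsilane) | Cc1cc(O[Si](C)(C)C(C)(C)C)cc(Br)c1O[Si](C)(C)C(C)(C)C | intermediate
24 | [2,5-bis(tert-butyldimethylsilyloxy)-3-methylphenyl]magnesium bromide | Cc1cc(O[Si](C)(C)C(C)(C)C)cc([Mg]Br)c1O[Si](C)(C)C(C)(C)C | intermediate (not isolated)
25 | tert-butyl{[(2E,5S,6E,10E)-1-[2,5-bis(tert-butyldimethylsilyloxy)-3-methylphenyl]-3,7,11-trimethyl-12-(4-methylfuran-2-yl)dodeca-2,6,10-trien-5-yl]oxy}dimethylsilane | C/C(=C\[C@@H](O[Si](C)(C)C(C)(C)C)C/C(C)=C/Cc1cc(O[Si](C)(C)C(C)(C)C)cc(C)c1O[Si](C)(C)C(C)(C)C)CC/C=C(\C)Cc1cc(C)co1 | intermediate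
26 | 2-[(2E,5S,6E,10E)-5-hydroxy-3,7,11-trimethyl-12-(4-methylfuran-2-yl)dodeca-2,6,10-trien-1-yl]-6-methylbenzene-1,4-diol | C/C(=C\[C@@H](O)C/C(C)=C/Cc1cc(O)cc(C)c1O)CC/C=C(\C)Cc1cc(C)co1 | target

**Totals**
Total step count: 17.
Longest linear sequence: 12 steps from geranyl acetate (steps 1, 2, 4, 5, 6, 7, 9, 10, 11, 12, 16, 17).

**Three steps most likely to fail**

Step 9 (enantioselectivity, or acid damage to the furan during the SiCl4 aldol). The fallback sets out from 10 and comes back at 16. Brown allylation of 10 with (−)-Ipc2B(allyl) (from (−)-Ipc2BOMe and allylmagnesium bromide, Et2O, −78 °C, NaBO3 work-up) attacks the Si face and gives (4S,5E,9E)-6,10-dimethyl-11-(4-methylfuran-2-yl)undeca-1,5,9-trien-4-ol F3. Silylation with TBSCl and imidazole gives its silyl ether tert-butyl{[(4S,5E,9E)-6,10-dimethyl-11-(4-methylfuran-2-yl)undeca-1,5,9-trien-4-yl]oxy}dimethylsilane F4. Tsuji–Wacker oxidation of the only monosubstituted alkene (PdCl2, CuCl, O2, DMF/H2O) gives the methyl ketone (4S,5E,9E)-4-[(tert-butyldimethylsilyl)oxy]-6,10-dimethyl-11-(4-methylfuran-2-yl)undeca-5,9-dien-2-one F5. Horner–Wadsworth–Emmons olefination with trimethyl phosphonoacetate and NaH in THF then gives 16 after chromatographic removal of the minor 2Z isomer. The cost is lower alkene selectivity in return for a stereocentre of well-established sense.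

Step 4 (SN2 against SN2′ in the alkynyl–allyl coupling, and the free diol). The fallback sets out from 3 and comes back at 9. Commercial 3-methylfuran-2(5H)-one is silylated (TBSOTf, Et3N, CH2Cl2, 0 °C) to tert-butyldimethyl[(3-methylfuran-2-yl)oxy]silane F1. This is alkylated at its free α-position by 3 with CF3CO2Ag in CH2Cl2 at −78 °C to give the butenolide (2E,6E)-3,7-dimethyl-8-(4-methyl-5-oxo-2,5-dihydrofuran-2-yl)octa-2,6-dien-1-yl acetate F2. i-Bu2AlH (4 equiv, CH2Cl2, −78 °C) reduces the lactone to the lactol and cleaves the acetate; on aqueous citric acid work-up the lactol loses water to give the 4-methylfuran and so 9 directly.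

Step 16 (Grignard formation from the hindered, electron-rich bromide and regiochemistry of the allylic substitution). The fallback sets out from 23 and 17 and comes back at 25. Miyaura borylation of 23 (bis(pinacolato)diboron, Pd(dppf)Cl2, KOAc, dioxane, 80 °C) gives 2-[2,5-bis(tert-butyldimethylsilyloxy)-3-methylphenyl]-4,4,5,5-tetramethyl-1,3,2-dioxaborolane F6. Alcohol 17 with methyl chloroformate and pyridine gives the allylic carbonate (2E,5S,6E,10E)-5-[(tert-butyldimethylsilyl)oxy]-3,7,11-trimethyl-12-(4-methylfuran-2-yl)dodeca-2,6,10-trien-1-yl methyl carbonate F7. A Suzuki–Miyaura allyl–aryl coupling through the π-allylpalladium species (Pd(PPh3)4, K2CO3, THF/H2O, 50 °C) delivers the aryl group to the less hindered CH2 terminus and gives 25.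

**Further compounds**
F1 | step 4 | tert-butyldimethyl[(3-methylfuran-2-yl)oxy]silane | Cc1ccoc1O[Si](C)(C)C(C)(C)C
F2 | step 4 | (2E,6E)-3,7-dimethyl-8-(4-methyl-5-oxo-2,5-dihydrofuran-2-yl)octa-2,6-dien-1-yl acetate (racemic) | CC(=O)OC/C=C(C)/CC/C=C(C)/CC1OC(=O)C(C)=C1
F3 | step 9 | (4S,5E,9E)-6,10-dimethyl-11-(4-methylfuran-2-yl)undeca-1,5,9-trien-4-ol | C/C(=C\[C@@H](O)CC=C)CC/C=C(\C)Cc1cc(C)co1
F4 | step 9 | tert-butyl{[(4S,5E,9E)-6,10-dimethyl-11-(4-methylfuran-2-yl)undeca-1,5,9-trien-4-yl]oxy}dimethylsilane | C/C(=C\[C@@H](O[Si](C)(C)C(C)(C)C)CC=C)CC/C=C(\C)Cc1cc(C)co1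
F5 | step 9 | (4S,5E,9E)-4-[(tert-butyldimethylsilyl)oxy]-6,10-dimethyl-11-(4-methylfuran-2-yl)undeca-5,9-dien-2-one | C/C(=C\[C@@H](O[Si](C)(C)C(C)(C)C)CC(C)=O)CC/C=C(\C)Cc1cc(C)co1
F6 | step 16 | 2-[2,5-bis(tert-butyldimethylsilyloxy)-3-methylphenyl]-4,4,5,5-tetramethyl-1,3,2-dioxaborolane | Cc1cc(O[Si](C)(C)C(C)(C)C)cc(B2OC(C)(C)C(C)(C)O2)c1O[Si](C)(C)C(C)(C)C
F7 | step 16 | (2E,5S,6E,10E)-5-[(tert-butyldimethylsilyl)oxy]-3,7,11-trimethyl-12-(4-methylfuran-2-yl)dodeca-2,6,10-trien-1-yl methyl carbonate | C/C(=C\[C@@H](O[Si](C)(C)C(C)(C)C)C/C(C)=C/COC(=O)OC)CC/C=C(\C)Cc1cc(C)co1
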